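The route (briarane numbering, defined below) cuts the cyclohexane at its CH(OH)–CH2 bond, C12–C13, as an aldol and at C1–C10 as a Michael addition, which reveals two achiral commercial fragments. In one pot, 3-methylpentane-2,4-dione adds to ethyl 3-methyl-4-oxobut-2-enoate, one acetyl group closes the six-membered ring, and the new C12 hydroxyl lactonises onto the C9 ester. The step exploits the 1,3-dioxygenated C12–C13–C14 unit of the cyclohexane, the quaternary C1 flanked by oxygenated C14 and C2 (a hidden symmetric diketone), and the cis C9/O12 pair, whose lactone bridge fixes four stereocentres. Chain extension at C3 and C9, ring-closing metathesis and a Reformatsky lactonisation complete the skeleton.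

Key step: step 1

Remark on numbering: C1 (quaternary, methyl C15), C2 (OAc), C3, C4, C5 (bears the ester carbon C16), C6, C7 (lactone oxygen), C8 (OH), C9 (OAc) and C10 form the ten-membered ring. C10, C11 (methyl C20), C12 (OH), C13, C14 (OAc) and C1 form the cyclohexane. C17 (methyl C18) and C19 (C=O) complete the γ-lactone.

Assumption: the quinine-derived squaramide is taken to deliver 1 to the Re face of C2 of 2; if the opposite sense is found, its quinidine-derived pseudo-enantiomer is used.

Step 1
Reactants: 1 3-methylpentane-2,4-dione; 2 ethyl (E)-3-methyl-4-oxobut-2-enoate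
Product: 5 bridged keto-lactone 2-acetyl-2,8-dimethyl-6-oxabicyclo[3.2.1]octane-3,7-dione, via Michael adduct 3 (not isolated), via ketol 4 (not isolated)
Conditions: quinine-derived 3,5-bis(trifluoromethyl)phenyl squaramide (10 mol %), PhMe, 0 °C to rt; then 10-camphorsulfonic acid (0.5 equiv), 5 Å molecular sieves, 45 °C
Reagents that add atoms: none
Why: The amine–squaramide pairs the enolate of 1 with hydrogen-bonded 2 and delivers the tertiary carbon to the less substituted alkene carbon, β to the aldehyde, on its Re face (C1–C10 bond; closest precedent: organocatalytic Michael additions of 1,3-dicarbonyls to 4-oxo-enoates); after acid is added the enol of one acetyl group attacks the protonated aldehyde (C12–C13 bond) as in the aldol half of a Robinson annulation, and the new hydroxyl is acylated by the neighbouring ester. The carbocycle closes in the 6-(enolendo)-exo-trig mode and the lactone in the 5-exo-trig mode. C10 is set by the catalyst; C11 (epimerisable through the aldehyde enol), C12 and C1 are set by a thermodynamic funnel, since the aldol is reversible and only the ketol whose hydroxyl is cis to the ester can lactonise, which forces the chair with axial C9 and O12, an equatorial C11 methyl and, at C1, an equatorial methyl and an axial acetyl (smaller A value, anti to the lactone carbonyl). The step needs discrimination between the two acetyl groups and suppression of dehydration to the cyclohexenone; the first rests on that chair preference and the second on capture of the hydroxyl as the lactone under amine-free acid, while the quaternary C1 rules out every other enolisation mode of the ketones.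

Step 2
Reactants: 5 bridged keto-lactone
Product: 6 hydroxy lactone 2-acetyl-3-hydroxy-2,8-dimethyl-6-oxabicyclo[3.2.1]octan-7-one (equatorial 14-OH cis to the acetyl group)
Conditions: NaBH4, CeCl3·7H2O, MeOH/CH2Cl2, −78 °C
Reagents that add atoms: none
Why: Luche reduction, in which the ring ketone reacts far faster than the axial, neopentyl-type acetyl group and hydride adds to C14 anti to the axial C1–acetyl bond (Felkin–Anh, axial attack on the locked chair, past a lactone bridge that carries no inward hydrogen) to give the equatorial alcohol, the cold cerium-buffered medium avoiding β-elimination of the lactone carboxylate.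

Step 3
Reactants: 6 hydroxy lactone
Product: 7 silyl ether (14-O-triethylsilyl ether of 6)
Conditions: Et3SiOTf, 2,6-lutidine, CH2Cl2, −78 to 0 °C
Reagents that add atoms: triethylsilyl trifluoromethanesulfonate, CC[Si](CC)(CC)OS(=O)(=O)C(F)(F)F
Why: Silylation with a silyl triflate protects the hindered C14 hydroxyl, so that the later enolate step cannot trigger a retro-aldol cleavage of the C1–C14 bond.

Step 4
Reactants: 7 silyl ether; 8 2,3-dibromoprop-1-ene
Product: 10 alkylated ketone 2-(4-bromopent-4-enoyl)-2,8-dimethyl-3-(triethylsilyloxy)-6-oxabicyclo[3.2.1]octan-7-one, via lithium enolate 9 (not isolated)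
Conditions: LiN(i-Pr)2, THF, −78 °C; then 8, DMPU, −78 to −40 °C
Reagents that add atoms: none
Why: Kinetic enolate alkylation, in which C3 is the only site that can be deprotonated (C1 is quaternary, C10 a bridgehead), the enolate on the axial acetyl group is trans-diaxial to the lactone carbonyl and cannot attack it, and the allylic bromide reacts by SN2 while the vinyl bromide stays as a masked acrylate.

Step 5
Reactants: 10 alkylated ketone
Product: 11 (2R)-carbinol 2-[(1R)-4-bromo-1-hydroxypent-4-en-1-yl]-2,8-dimethyl-3-(triethylsilyloxy)-6-oxabicyclo[3.2.1]octan-7-one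
Conditions: (S)-2-methyl-CBS-oxazaborolidine (0.3 equiv), BH3·SMe2, THF, −20 °C
Reagents that add atoms: none
Why: Corey–Bakshi–Shibata reduction, in which the quaternary C1 is the large and the C3 methylene the small ketone substituent, so that the (S)-catalyst delivers hydride to give the (2R)-alcohol under reagent control while lactone and vinyl bromide are left untouched at low temperature.

Step 6
Reactants: 11 (2R)-carbinol
Product: 12 bis-silyl lactone (2,14-bis(triethylsilyl) ether)
Conditions: Et3SiOTf, 2,6-lutidine, CH2Cl2, −78 to 0 °C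
Reagents that add atoms: triethylsilyl trifluoromethanesulfonate, CC[Si](CC)(CC)OS(=O)(=O)C(F)(F)F
Why: Silylation of the neopentyl-type C2 hydroxyl, which would otherwise consume organometallic reagents and lactonise onto the later C16 ester.

Step 7
Reactants: 12 bis-silyl lactone
Product: 13 bridged lactol (6-oxabicyclo[3.2.1]octan-7-ol, both anomers)
Conditions: i-Bu2AlH (1.2 equiv), CH2Cl2, −78 °C; aqueous potassium sodium tartrate (KNaC4H4O6) work-up
Reagents that add atoms: none
Why: Partial reduction of a lactone to the lactol, whose tetrahedral aluminium hemiacetal is stable at −78 °C, gives C9 at the aldehyde oxidation level while the vinyl bromide and silyl ethers are inert.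

Step 8
Reactants: 13 lactol; 14 2-bromo-3,3-diethoxyprop-1-ene
Product: 16 9,12-diol carrying the (9R)-allylic alcohol with the C8 methylene and C7 diethyl acetal, via vinyllithium reagent 15 (not isolated)
Conditions: 14, t-BuLi (2 equiv), Et2O, −78 °C; then 13 (0.3 equiv), THF, −78 to −40 °C; H2O
Reagents that add atoms: none
Why: Bromine–lithium exchange gives 15, one equivalent of which opens the lactol to the C9 aldehyde alkoxide, and 1,2-addition should then follow the Felkin–Anh model (attack anti to the quaternary C1, reinforced by lithium bridging to the C12 alkoxide) to set (9R).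

Step 9
Reactants: 16 9,12-diol
Product: 17 mono-silyl ether (12-O-tert-butyldimethylsilyl ether with free 9-OH)
Conditions: t-BuMe2SiCl (1.3 equiv), imidazole, DMF, 0 °C
Reagents that add atoms: tert-butyldimethylsilyl chloride, CC(C)(C)[Si](C)(C)Cl
Why: Selective silylation, since the ring hydroxyl at C12 is flanked by a methylene while the C9 hydroxyl lies between the C10 methine next to quaternary C1 and the fully substituted C8.

Step 10
Reactants: 17 vinyl bromide
Product: 18 methyl acrylate (C5 with exocyclic methylene and the C16 methyl ester)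
Conditions: Pd(OAc)2 (5 mol %), Xantphos (6 mol %), CO (1 atm), MeOH, i-Pr2NEt, DMF, 60 °C
Reagents that add atoms: carbon monoxide, [C-]#[O+]; methanol, CO
Why: Palladium-catalysed alkoxycarbonylation of the 2-bromoalkene installs C16, and it is run before any allylic acetate exists so that zerovalent palladium has no competing ionisation pathway.

Step 11
Reactants: 18 acrylate
Product: 19 triol (2,9,14-triol)
Conditions: HF·pyridine, pyridine, THF, 0 °C
Reagents that add atoms: none
Why: Selective desilylation, in which the two triethylsilyl ethers are cleaved by buffered fluoride much faster than the secondary tert-butyldimethylsilyl ether at C12 and the diethyl acetal is not affected.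

Step 12
Reactants: 19 triol
Product: 20 triacetate (2,9,14-triacetate)
Conditions: Ac2O, DMAP, pyridine, rt
Reagents that add atoms: acetic anhydride, CC(=O)OC(C)=O
Why: DMAP-catalysed acylation of the three secondary hydroxyls fixes the final acetate pattern, because O12 is silylated and O7 and O8 do not exist yet.

Step 13
Reactants: 20 triacetate acetal
Product: 21 C7 enal (2-substituted acrolein)
Conditions: pyridinium p-toluenesulfonate, acetone/H2O (10:1), 40 °C
Reagents that add atoms: water, O
Why: Acid-catalysed hydrolysis of the allylic-type diethyl acetal is fast under conditions that leave the acetates, the methyl ester and the silyl ether intact.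

Step 14
Reactants: 21 enal; 22 iodoethene
Product: 23 (7S)-bis-allylic alcohol
Conditions: CrCl2 (4 equiv), chiral oxazoline–sulfonamide ligand (4.4 equiv), Et3N (4.4 equiv), NiCl2 (5 mol %), THF, rt
Reagents that add atoms: none
Why: Asymmetric Nozaki–Hiyama–Kishi reaction, aldehyde-selective in the presence of acetates and the acrylate, in which the ligand enantiomer that directs the vinyl group to the Si face of the C7 aldehyde is used so that reagent control overrides the modest 1,3-bias from C9 and sets (7S).

Step 15
Reactants: 23 (7S)-alcohol; 24 2-bromopropanoyl bromide (racemic)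
Product: 25 triene ester (7-O-(2-bromopropanoyl) ester of 23)
Conditions: pyridine, CH2Cl2, −20 °C
Reagents that add atoms: none
Why: Acylation of the only free hydroxyl with an acid bromide proceeds with retention at C7 and brings in C17, C18 and C19 (the α-centre is racemic and is destroyed in step 18).

Step 16
Reactants: 25 triene ester
Product: 26 ten-membered ring olefin (C5=C6 with C4 and C7 cis)
Conditions: second-generation Hoveyda–Grubbs catalyst (15 mol %), 1,4-benzoquinone (20 mol %), PhMe (1 mM), 80 °C
Reagents that add atoms: none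
Why: Ring-closing metathesis between the C6 vinyl group and the acrylate methylene, possible because the trans-disposed C1 and C10 arms lie gauche in the cyclohexane conformer that places both pseudo-equatorially, with ring strain enforcing the cis ring olefin (the E isomer by CIP) and the flanked 1,1-disubstituted C8 methylene remaining a bystander.

Step 17
Reactants: 26 ring olefin
Product: 28 C8 ketone, via ozonide 27 (not isolated)
Conditions: O3 (1 equiv), CH2Cl2, −78 °C; then PPh3, −78 °C to rt
Reagents that add atoms: ozone, [O-][O+]=O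
Why: Ozonolysis, in which electrophilic ozone cleaves the C8 methylene in preference to the ester-conjugated C5=C6 bond and reductive cleavage of ozonide 27 gives the ketone.

Step 18
Reactants: 28 keto bromo ester
Product: 30 silyl-protected target (12-O-tert-butyldimethylsilyl ether; γ-lactone bearing the tertiary 8-OH), via zinc enolate 29 (not isolated)
Conditions: Zn dust (activated with Me3SiCl), THF, 45 °C
Reagents that add atoms: none
Why: Intramolecular Reformatsky reaction, in which zinc inserts into the C–Br bond without touching acetates, enoate or ketone, the chelated enolate 29 attacks C8 in the 5-exo-trig mode on the face that keeps C6–C7–C8–C9 antiperiplanar (trans ring fusion, 8-OH cis to C6), and the C17 methyl takes the less crowded position cis to the 8-OH and trans to C9, as in the target.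

Step 19
Reactants: 30 silyl ether
Product: 31 CNP0233742.2
Conditions: HF·pyridine, pyridine, THF, 0 °C to rt
Reagents that add atoms: none
Why: Fluoride-mediated desilylation frees the C12 hydroxyl without acyl migration, the three acetates, both esters and the tertiary 8-OH being stable to buffered HF.

Compound list
1 | 3-methylpentane-2,4-dione | CC(=O)C(C)C(C)=O | starting material
2 | ethyl (E)-3-methyl-4-oxobut-2-enoate | CCOC(=O)/C=C(\C)C=O | starting material
3 | ethyl (2S)-3-methyl-2-(3-methyl-2,4-dioxopentan-3-yl)-4-oxobutanoate (C10 fixed, C11 epimers equilibrating) | CCOC(=O)[C@@H](C(C)C=O)C(C)(C(C)=O)C(C)=O | intermediate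
4 | ethyl 2-acetyl-5-hydroxy-2,6-dimethyl-3-oxocyclohexane-1-carboxylate (ester, C11 methyl, C12 hydroxyl and C1 methyl all cis) | CCOC(=O)[C@H]1[C@@H](C)[C@@H](O)CC(=O)[C@]1(C)C(C)=O | intermediate
5 | 2-acetyl-2,8-dimethyl-6-oxabicyclo[3.2.1]octane-3,7-dione (C1 methyl equatorial, acetyl axial, C11 methyl syn to the lactone bridge) | O=C2[C@H]1[C@@H](C)[C@@H](O2)CC(=O)[C@]1(C)C(C)=O | intermediate
6 | 2-acetyl-3-hydroxy-2,8-dimethyl-6-oxabicyclo[3.2.1]octan-7-one (equatorial 14-OH) | O=C2[C@H]1[C@@H](C)[C@@H](O2)C[C@H](O)[C@]1(C)C(C)=O | intermediate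
7 | 14-O-triethylsilyl ether of 6 | O=C2[C@H]1[C@@H](C)[C@@H](O2)C[C@H](O[Si](CC)(CC)CC)[C@]1(C)C(C)=O | intermediate
8 | 2,3-dibromoprop-1-ene | BrCC(Br)=C | starting material
9 | lithium enolate of 7 (acetyl methyl deprotonated) | O=C2[C@H]1[C@@H](C)[C@@H](O2)C[C@H](O[Si](CC)(CC)CC)[C@]1(C)C(=C)O[Li] | intermediate
10 | 2-(4-bromopent-4-enoyl)-2,8-dimethyl-3-(triethylsilyloxy)-6-oxabicyclo[3.2.1]octan-7-one | O=C2[C@H]1[C@@H](C)[C@@H](O2)C[C@H](O[Si](CC)(CC)CC)[C@]1(C)C(=O)CCC(Br)=C | intermediate
11 | (2R)-carbinol from 10 | O=C2[C@H]1[C@@H](C)[C@@H](O2)C[C@H](O[Si](CC)(CC)CC)[C@]1(C)[C@H](O)CCC(Br)=C | intermediate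
12 | 2,14-bis(triethylsilyl) ether of the lactone | O=C2[C@H]1[C@@H](C)[C@@H](O2)C[C@H](O[Si](CC)(CC)CC)[C@]1(C)[C@H](O[Si](CC)(CC)CC)CCC(Br)=C | intermediate
13 | bridged lactol (C9 anomers) | OC2[C@H]1[C@@H](C)[C@@H](O2)C[C@H](O[Si](CC)(CC)CC)[C@]1(C)[C@H](O[Si](CC)(CC)CC)CCC(Br)=C | intermediate
14 | 2-bromo-3,3-diethoxyprop-1-ene | CCOC(OCC)C(Br)=C | starting material
15 | (3,3-diethoxyprop-1-en-2-yl)lithium | CCOC(OCC)C([Li])=C | intermediate
16 | (9R)-9,12-diol with C8 methylene, C7 diethyl acetal, 2,14-bis(triethylsilyl) ethers and C5 vinyl bromide | CCOC(OCC)C(=C)[C@H](O)[C@H]1[C@@H](C)[C@@H](O)C[C@H](O[Si](CC)(CC)CC)[C@]1(C)[C@H](O[Si](CC)(CC)CC)CCC(Br)=C | intermediate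
17 | 12-O-tert-butyldimethylsilyl ether of 16 | CCOC(OCC)C(=C)[C@H](O)[C@H]1[C@@H](C)[C@@H](O[Si](C)(C)C(C)(C)C)C[C@H](O[Si](CC)(CC)CC)[C@]1(C)[C@H](O[Si](CC)(CC)CC)CCC(Br)=C | intermediate
18 | methyl acrylate from 17 (C16 ester on C5) | CCOC(OCC)C(=C)[C@H](O)[C@H]1[C@@H](C)[C@@H](O[Si](C)(C)C(C)(C)C)C[C@H](O[Si](CC)(CC)CC)[C@]1(C)[C@H](O[Si](CC)(CC)CC)CCC(=C)C(=O)OC | intermediate
19 | 2,9,14-triol | CCOC(OCC)C(=C)[C@H](O)[C@H]1[C@@H](C)[C@@H](O[Si](C)(C)C(C)(C)C)C[C@H](O)[C@]1(C)[C@H](O)CCC(=C)C(=O)OC | intermediate
20 | 2,9,14-triacetate | CCOC(OCC)C(=C)[C@H](OC(C)=O)[C@H]1[C@@H](C)[C@@H](O[Si](C)(C)C(C)(C)C)C[C@H](OC(C)=O)[C@]1(C)[C@H](OC(C)=O)CCC(=C)C(=O)OC | intermediate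
21 | C7 enal | O=CC(=C)[C@H](OC(C)=O)[C@H]1[C@@H](C)[C@@H](O[Si](C)(C)C(C)(C)C)C[C@H](OC(C)=O)[C@]1(C)[C@H](OC(C)=O)CCC(=C)C(=O)OC | intermediate
22 | iodoethene | C=CI | starting material
23 | (7S)-bis-allylic alcohol | C=C[C@H](O)C(=C)[C@H](OC(C)=O)[C@H]1[C@@H](C)[C@@H](O[Si](C)(C)C(C)(C)C)C[C@H](OC(C)=O)[C@]1(C)[C@H](OC(C)=O)CCC(=C)C(=O)OC | intermediate
24 | 2-bromopropanoyl bromide (racemic) | CC(Br)C(=O)Br | starting material
25 | 7-O-(2-bromopropanoyl) ester of 23 | C=C[C@H](OC(=O)C(C)Br)C(=C)[C@H](OC(C)=O)[C@H]1[C@@H](C)[C@@H](O[Si](C)(C)C(C)(C)C)C[C@H](OC(C)=O)[C@]1(C)[C@H](OC(C)=O)CCC(=C)C(=O)OC | intermediate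
26 | ten-membered ring olefin with C8 methylene | COC(=O)/C1=C/[C@H](OC(=O)C(C)Br)C(=C)[C@H](OC(C)=O)[C@H]2[C@@H](C)[C@@H](O[Si](C)(C)C(C)(C)C)C[C@H](OC(C)=O)[C@]2(C)[C@H](OC(C)=O)CC1 | intermediate
27 | spiro-1,2,4-trioxolane (ozonide) at C8 | COC(=O)/C1=C/[C@H](OC(=O)C(C)Br)C3(OOCO3)[C@H](OC(C)=O)[C@H]2[C@@H](C)[C@@H](O[Si](C)(C)C(C)(C)C)C[C@H](OC(C)=O)[C@]2(C)[C@H](OC(C)=O)CC1 | intermediate
28 | C8 ketone | COC(=O)/C1=C/[C@H](OC(=O)C(C)Br)C(=O)[C@H](OC(C)=O)[C@H]2[C@@H](C)[C@@H](O[Si](C)(C)C(C)(C)C)C[C@H](OC(C)=O)[C@]2(C)[C@H](OC(C)=O)CC1 | intermediate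
29 | bromozinc enolate of the C7 propanoate | COC(=O)/C1=C/[C@H](OC(=CC)O[Zn]Br)C(=O)[C@H](OC(C)=O)[C@H]2[C@@H](C)[C@@H](O[Si](C)(C)C(C)(C)C)C[C@H](OC(C)=O)[C@]2(C)[C@H](OC(C)=O)CC1 | intermediate
30 | 12-O-tert-butyldimethylsilyl ether of the target | COC(=O)/C1=C/[C@@H]2OC(=O)[C@H](C)[C@@]2(O)[C@H](OC(C)=O)[C@H]2[C@@H](C)[C@@H](O[Si](C)(C)C(C)(C)C)C[C@H](OC(C)=O)[C@]2(C)[C@H](OC(C)=O)CC1 | intermediate
31 | CNP0233742.2 | COC(=O)/C1=C/[C@@H]2OC(=O)[C@H](C)[C@@]2(O)[C@H](OC(C)=O)[C@H]2[C@@H](C)[C@@H](O)C[C@H](OC(C)=O)[C@]2(C)[C@H](OC(C)=O)CC1 | target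

Total step count: 19
Longest linear sequence: 19 steps (from 1 and 2; compounds 8, 14, 22 and 24 are bought)

Steps most likely to fail

Step 1. The funnel may be incomplete: the two acetyl groups may be discriminated poorly, and ketol or keto-lactone may be lost by dehydration or β-elimination under the acidic cascade conditions. The fallback sets out from 1 and 2 and separates the events. The Michael addition is run as in step 1 but stopped before acid is added, and adduct 3 is isolated. The ring is then closed by enamine catalysis with the proline enantiomer matched to C10 (DMSO, rt), which adds catalyst control to the choice between the acetyl groups and should give ketol 4 without dehydration. Hydroxyl-directed anti reduction of the C14 ketone (Me4NBH(OAc)3, AcOH/MeCN, −25 °C) gives the diol ester F1, which can no longer eliminate and has C14 set by intramolecular hydride delivery. Lactonisation (10-camphorsulfonic acid, PhMe, 60 °C) then selects the cis hydroxy ester and comes back to the route at compound 6, so that step 2 is by-passed as well.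

Step 16. Catalyst loading on the deactivated allylic C6 vinyl group may be slow and unselective, so that cross-metathesis oligomers and decomposition win over closure onto the hindered acrylate. The fallback is a relay ring-closing metathesis and sets out from 21. Nozaki–Hiyama–Kishi coupling with (E)-1-iodohepta-1,6-diene under the conditions of step 14 gives the relay carbinol F2, and acylation as in step 15 gives the relay ester F3. With second-generation Grubbs catalyst (PhMe, 1 mM, 50 °C) the carbene forms on the unhindered terminal olefin, expels cyclopentene and is thereby delivered intramolecularly to C6, from where it closes onto the acrylate. The fallback comes back to the route at compound 26.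

Step 14. Facial selectivity may be poor if the chiral chromium reagent is mismatched with the substrate bias, giving mainly the C7 epimer. The fallback corrects the centre by inversion instead of controlling the addition, and sets out from 21. A ligand-free Nozaki–Hiyama–Kishi vinylation (CrCl2, NiCl2, DMF) is run under substrate control, which through the chelated s-trans enal attacked anti to C10 should favour the (7R)-carbinol F4. F4 is esterified with 2-bromopropanoic acid under Mitsunobu conditions (PPh3, diisopropyl azodicarboxylate, PhMe, 0 °C) with inversion at C7 and comes back to the route at compound 25, by-passing step 15.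

Further compounds
F1 | step 1 | ethyl 2-acetyl-3,5-dihydroxy-2,6-dimethylcyclohexane-1-carboxylate (anti-1,3-diol, ester cis to the C12 hydroxyl) | CCOC(=O)[C@H]1[C@@H](C)[C@@H](O)C[C@H](O)[C@]1(C)C(C)=O
F2 | step 16 | (7S)-relay carbinol bearing an (E)-hepta-1,6-dienyl group on C7 | C=CCCC/C=C/[C@H](O)C(=C)[C@H](OC(C)=O)[C@H]1[C@@H](C)[C@@H](O[Si](C)(C)C(C)(C)C)C[C@H](OC(C)=O)[C@]1(C)[C@H](OC(C)=O)CCC(=C)C(=O)OC
F3 | step 16 | 7-O-(2-bromopropanoyl) ester of F2 | C=CCCC/C=C/[C@H](OC(=O)C(C)Br)C(=C)[C@H](OC(C)=O)[C@H]1[C@@H](C)[C@@H](O[Si](C)(C)C(C)(C)C)C[C@H](OC(C)=O)[C@]1(C)[C@H](OC(C)=O)CCC(=C)C(=O)OC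
F4 | step 14 | (7R)-bis-allylic alcohol (C7 epimer of 23) | C=C[C@@H](O)C(=C)[C@H](OC(C)=O)[C@H]1[C@@H](C)[C@@H](O[Si](C)(C)C(C)(C)C)C[C@H](OC(C)=O)[C@]1(C)[C@H](OC(C)=O)CCC(=C)C(=O)OC
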